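**Assumption:** the target (C30H32O2) has no stereocentre and the indenone–azulene axis is not configurationally defined, so there is no enantiomer to select; the one stereocentre met on the way (C3 of the indanones) is carried racemic and erased in step 4.

**Retrosynthetic overview**
1. Last bond: indenone C2–azulene C3, by Pd-catalysed C–H arylation of commercial guaiazulene with a 2-bromoindenone.
2. The 2-bromoindenone comes from the 3-methylindan-1-one by bromination/dehydrobromination.
3. The isobutyryl group comes from an aryl bromide (Br–Li exchange, Weinreb amide) with the indanone carbonyl masked as a dioxolane.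
4. The five-membered ketone ring is formed first, on 4-bromotoluene, by Friedel–Crafts acylation/Nazarov cyclization with crotonyl chloride.
5. Ring order: benzene ring (bought) → cyclopentanone ring → indenone → coupling to the intact, bought azulene.

**Route**

Step 1
Reactants: 1 4-bromotoluene; 2 (E)-crotonyl chloride
Product: 4 racemic 4-bromo-3,7-dimethylindan-1-one, via enone 3 (not isolated)
Conditions: AlCl3 (1.3 equiv), CH2Cl2, 0 °C to rt; crude enone then in conc. H2SO4, 90 °C
Reagents that add atoms: (E)-crotonyl chloride 2, C/C=C/C(Cl)=O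
Why: Friedel–Crafts acylation goes ortho to the activating methyl group (para is blocked by Br), and the protonated aryl propenyl ketone 3 then closes by Nazarov-type cyclization at the only free position ortho to the acyl group, giving 4 as a racemate.

Step 2
Reactants: 4 racemic 4-bromo-3,7-dimethylindan-1-one
Product: 5 racemic 4'-bromo-3',7'-dimethyl-2',3'-dihydrospiro[1,3-dioxolane-2,1'-indene]
Conditions: (Me3SiOCH2)2 (1.5 equiv), Me3SiOTf (5 mol %), CH2Cl2, −78 °C to rt
Reagents that add atoms: 1,2-bis(trimethylsilyloxy)ethane, C[Si](C)(C)OCCO[Si](C)(C)C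
Why: Noyori ketalization, driven by formation of the Si–O–Si bond, masks the only carbonyl so that the aryl bromide can be lithiated, and no stereocentre is touched.

Step 3
Reactants: 5 racemic bromo ketal; 6 N-methoxy-N-methylisobutyramide
Product: 9 racemic 4-isobutyryl-3,7-dimethylindan-1-one, via aryllithium 7 (not isolated), via ketal ketone 8 (not isolated)
Conditions: n-BuLi (1.1 equiv), THF, −78 °C; 6 (1.3 equiv), −78 to 0 °C; then 2 M aq. HCl, THF, rt
Reagents that add atoms: N-methoxy-N-methylisobutyramide 6, CC(C)C(=O)N(C)OC; water, O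
Why: Bromine–lithium exchange is faster than any deprotonation at −78 °C, aryllithium 7 adds once to the Weinreb amide (Weinreb ketone synthesis, stable chelated adduct), and the aqueous HCl quench releases the ketone and hydrolyses the dioxolane in the same pot, leaving C3 racemic.

Step 4
Reactants: 9 racemic 4-isobutyryl-3,7-dimethylindan-1-one
Product: 13 2-bromo-4-isobutyryl-3,7-dimethylinden-1-one, via benzylic bromide 10 (not isolated), via indenone 11 (not isolated), via dibromide 12 (not isolated)
Conditions: NBS (2.1 equiv), AIBN (5 mol %), PhCF3, 85 °C; then Et3N (3 equiv), 0 °C to rt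
Reagents that add atoms: N-bromosuccinimide, O=C1CCC(=O)N1Br
Why: Wohl–Ziegler bromination at the tertiary benzylic C3–H, loss of HBr to indenone 11, addition of the Br2 formed from HBr and NBS, and Et3N-induced E1cB loss of HBr from dibromide 12 give the 2-bromoindenone and remove the only stereocentre.

Step 5
Reactants: 13 2-bromo-4-isobutyryl-3,7-dimethylinden-1-one; 14 guaiazulene (7-isopropyl-1,4-dimethylazulene)
Product: 15 2-(5-isopropyl-3,8-dimethylazulen-1-yl)-4-isobutyryl-3,7-dimethylinden-1-one (target)
Conditions: 14 (1.5 equiv), Pd(OAc)2 (2 mol %), potassium acetate (2 equiv), DMAc, 120 °C, argon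
Reagents that add atoms: guaiazulene 14, Cc1ccc(C(C)C)cc2c(C)ccc1-2
Why: Direct C–H arylation, in which the vinyl bromide adds oxidatively to zerovalent palladium, acetate-assisted palladation takes place at C3 of guaiazulene (its most nucleophilic position, favoured in polar DMAc) and reductive elimination forms the C2–azulenyl bond without creating a stereocentre.

**Compound list**
1 | 4-bromotoluene | Cc1ccc(Br)cc1 | starting material
2 | (E)-crotonyl chloride [(E)-but-2-enoyl chloride] | C/C=C/C(Cl)=O | starting material
3 | (E)-1-(5-bromo-2-methylphenyl)but-2-en-1-one | C/C=C/C(=O)c1cc(Br)ccc1C | intermediate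
4 | 4-bromo-3,7-dimethylindan-1-one (racemic) | CC1CC(=O)c2c(C)ccc(Br)c21 | intermediate
5 | 4'-bromo-3',7'-dimethyl-2',3'-dihydrospiro[1,3-dioxolane-2,1'-indene] (racemic) | CC1CC2(OCCO2)c2c(C)ccc(Br)c21 | intermediate
6 | N-methoxy-N-methylisobutyramide | CC(C)C(=O)N(C)OC | starting material
7 | (3',7'-dimethyl-2',3'-dihydrospiro[1,3-dioxolane-2,1'-inden]-4'-yl)lithium (racemic) | CC1CC2(OCCO2)c2c(C)ccc([Li])c21 | intermediate
8 | 1-(3',7'-dimethyl-2',3'-dihydrospiro[1,3-dioxolane-2,1'-inden]-4'-yl)-2-methylpropan-1-one (racemic) | CC1CC2(OCCO2)c2c(C)ccc(C(=O)C(C)C)c21 | intermediate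
9 | 4-isobutyryl-3,7-dimethylindan-1-one [3,7-dimethyl-4-(2-methylpropanoyl)indan-1-one] (racemic) | CC1CC(=O)c2c(C)ccc(C(=O)C(C)C)c21 | intermediate
10 | 3-bromo-4-isobutyryl-3,7-dimethylindan-1-one (racemic) | CC1(Br)CC(=O)c2c(C)ccc(C(=O)C(C)C)c21 | intermediate
11 | 4-isobutyryl-3,7-dimethylinden-1-one | CC1=CC(=O)c2c(C)ccc(C(=O)C(C)C)c21 | intermediate
12 | 2,3-dibromo-4-isobutyryl-3,7-dimethylindan-1-one (racemic diastereomer mixture) | CC1(Br)C(Br)C(=O)c2c(C)ccc(C(=O)C(C)C)c21 | intermediate
13 | 2-bromo-4-isobutyryl-3,7-dimethylinden-1-one | CC1=C(Br)C(=O)c2c(C)ccc(C(=O)C(C)C)c21 | intermediate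
14 | guaiazulene (7-isopropyl-1,4-dimethylazulene) | Cc1ccc(C(C)C)cc2c(C)ccc1-2 | starting material
15 | 2-(5-isopropyl-3,8-dimethylazulen-1-yl)-4-isobutyryl-3,7-dimethylinden-1-one (achiral) | CC1=C(c2cc(C)c3cc(C(C)C)ccc(C)c2-3)C(=O)c2c(C)ccc(C(=O)C(C)C)c21 | target

**Totals:** 5 steps; longest linear sequence 5 steps (1 → 4 → 5 → 9 → 13 → 15); guaiazulene 14 is bought and used in the last step.

**Three steps most likely to fail, with fallbacks**

Step 1. The risk is that ring closure onto an acyl-deactivated ring next to bromine stalls, or that bromine scrambles under the Lewis acid. The fallback sets out from crotonyl chloride 2 and comes back at 4. It closes the ring by acylation of a ring that carries no acyl group. Compound 2 is quenched into ethanol/Et3N to give ethyl (E)-but-2-enoate F1. Hayashi–Miyaura conjugate addition of commercial (2-bromo-5-methylphenyl)boronic acid F2 to F1 ([RhCl(C8H12)]2 with C8H12 = 1,5-cyclooctadiene, KOH, dioxane/H2O, 60 °C) gives racemic ethyl 3-(2-bromo-5-methylphenyl)butanoate F3. Saponification (LiOH, THF/H2O) gives 3-(2-bromo-5-methylphenyl)butanoic acid F4. Intramolecular Friedel–Crafts acylation of F4 (P2O5 in CH3SO3H, 60 °C) can only occur at the free position ortho to both the side chain and the methyl group, and gives 4.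

Step 4. The risk is competing bromination at the isobutyryl methine or at the aryl methyl group. The fallback sets out from 9 and comes back at 13. It uses site-selective enolate chemistry in place of radical bromination. LiN(SiMe3)2 in THF at −78 °C removes a proton from the less hindered, more acidic indanone CH2 to give the lithium enolate F5, which Me3SiCl traps as 1-[1,4-dimethyl-3-(trimethylsilyloxy)-1H-inden-7-yl]-2-methylpropan-1-one F6. Saegusa–Ito oxidation of F6 (Pd(OAc)2, 1.05 equiv, CH3CN, rt) gives indenone 11, now isolated. Br2 (1.0 equiv, CH2Cl2, 0 °C) adds to the strained enone double bond of 11 to give dibromide 12, and Et3N eliminates HBr to give 13.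

Step 5. The risk is poor C3 versus C2 or C4-methyl selectivity on guaiazulene, or decomposition of the bromoindenone at 120 °C. The fallback sets out from guaiazulene 14 and comes back at 15. It replaces C–H activation by a Suzuki–Miyaura coupling with a pre-formed azulenyl boronate. NBS in THF at −78 °C gives 3-bromo-7-isopropyl-1,4-dimethylazulene F7, which is unstable and is not warmed. Treatment at once with n-BuLi gives (5-isopropyl-3,8-dimethylazulen-1-yl)lithium F8. Quenching with 2-isopropoxy-4,4,5,5-tetramethyl-1,3,2-dioxaborolane gives 2-(5-isopropyl-3,8-dimethylazulen-1-yl)-4,4,5,5-tetramethyl-1,3,2-dioxaborolane F9. Coupling of F9 with 13 (Pd(PPh3)4, K2CO3, toluene/EtOH/H2O, 80 °C) gives 15.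

**Further compounds**
F1 | step 1 | ethyl (E)-but-2-enoate | CCOC(=O)/C=C/C
F2 | step 1 | (2-bromo-5-methylphenyl)boronic acid | Cc1ccc(Br)c(B(O)O)c1
F3 | step 1 | ethyl 3-(2-bromo-5-methylphenyl)butanoate (racemic) | CCOC(=O)CC(C)c1cc(C)ccc1Br
F4 | step 1 | 3-(2-bromo-5-methylphenyl)butanoic acid (racemic) | CC(CC(=O)O)c1cc(C)ccc1Br
F5 | step 4 | lithium enolate of 9 at the indanone carbonyl (racemic) | CC1C=C(O[Li])c2c(C)ccc(C(=O)C(C)C)c21
F6 | step 4 | 1-[1,4-dimethyl-3-(trimethylsilyloxy)-1H-inden-7-yl]-2-methylpropan-1-one (racemic) | CC1C=C(O[Si](C)(C)C)c2c(C)ccc(C(=O)C(C)C)c21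
F7 | step 5 | 3-bromo-7-isopropyl-1,4-dimethylazulene | Cc1ccc(C(C)C)cc2c(C)cc(Br)c1-2
F8 | step 5 | (5-isopropyl-3,8-dimethylazulen-1-yl)lithium | Cc1ccc(C(C)C)cc2c(C)cc([Li])c1-2
F9 | step 5 | 2-(5-isopropyl-3,8-dimethylazulen-1-yl)-4,4,5,5-tetramethyl-1,3,2-dioxaborolane | Cc1ccc(C(C)C)cc2c(C)cc(B3OC(C)(C)C(C)(C)O3)c1-2
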